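The readings are calculated for substances that don't exist.

Minutes cannot place these flasks: at 90.0 min larch holds an excess of right-handed over left-handed substrate of 26.5%, cedar 38.3%. I count the dose instead: loading of free catalyst times time, in units of larch's last reading. Cedar at 50.0 min has dose 0.997 and holds 19.9% of left-handed substrate, close to larch's 20.7%.

the same everywhere: left-handed substrate 0.020 M; right-handed substrate 0.020 M; added ligand 21 µM

| run | reagent | free catalyst | remark | time |
|---|---|---|---|---|
| larch | 2.5 equiv | 0.078 mol% | run made earlier |  |
| cedar | 2.5 equiv | 0.14 mol% | run made earlier |  |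
| Monday's | 2.50 equiv | 0.1 mol% |  | 3.0 h |
| Saturday's | 2.50 equiv | 0.2 mol% |  | 3.0 h |

| run | time / min | right-handed substrate / % | left-handed substrate / % |
|---|---|---|---|
| larch | 5.00 | 49.4 | 47.4 |
| larch | 15.0 | 47.1 | 41.3 |
| larch | 25.0 | 44.5 | 36.9 |
| larch | 40.0 | 42.4 | 31.1 |
| larch | 50.0 | 40.7 | 28.8 |
| larch | 80.0 | 36.9 | 23.0 |
| larch | 90.0 | 35.6 | 20.7 |
| cedar | 5.00 | 48.2 | 44.6 |
| cedar | 15.0 | 45.0 | 35.6 |
| cedar | 25.0 | 41.6 | 28.8 |
| cedar | 40.0 | 37.9 | 22.0 |
| cedar | 50.0 | 35.7 | 19.9 |
| cedar | 80.0 | 30.1 | 13.1 |
| cedar | 90.0 | 28.9 | 12.9 |

(readings scatter by 0.3 percentage points)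

- free catalyst is single-handed; left-handed substrate and right-handed substrate are mirror images of each other, charged as a racemate, each of them at the stated concentration
- an excess is the difference of the two amounts in percent of their sum
- an excess is below zero if the other one leads

- the flask that ends with the higher excess of right-handed substrate over left-handed substrate among what is left of the two, or "neither" when 2 percentage points or less lies between them (Monday's / Saturday's / neither)
- excess of right-handed substrate over left-handed substrate among what is left of the two at the end, Monday's
- excess of right-handed substrate over left-handed substrate among what is left of the two at the end, Saturday's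

What does a doubling of dose buy? From larch to cedar at their last readings the dose grows by a factor of 1.79 and the excess by 12 percentage points, so I read a gain per doubling of dose of 14 points.

Where do the new flasks stand? Monday's dose is 2.56, Saturday's 5.13, twice as much in the same 3.0 h. Laying these doublings onto larch, I reckon Monday's at 45.5% and Saturday's at 59.5%. The gap is one gain, more than the margin of 2 points, so I put Saturday's ahead.

The forecast also names Saturday's, but with 41% and 49%, both lower than my figures: “The excess plateaus near 57%, so Saturday's leads modestly.”

The flasks give Saturday's as the leader, with 40.7% for Monday's and 59.3% for Saturday's.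

    reagent + free catalyst → spent catalyst (k = 1.13 M⁻¹ h⁻¹)
    free catalyst + added ligand ⇌ idle complex, settled at all times (K = 19000 M⁻¹)
    reagent + free catalyst + right-handed substrate → free catalyst + right-handed product (k = 4.62 × 10⁵ M⁻² h⁻¹)
    left-handed substrate ⇌ right-handed substrate (k = 0.0989 h⁻¹)
    reagent + free catalyst + left-handed substrate → free catalyst + left-handed product (k = 1.42 × 10⁶ M⁻² h⁻¹)
    free catalyst ⇌ dormant form (K = 1.29, k = 0.0882 h⁻¹)

That doubling brought 19 points against my 14 points, and the loading may be called the main reason for the gap: Saturday's flask holds 59.3%, and at Monday's loading it holds 40.7%. Monday's flask stopped at 80 min has dose 1.14, which counts to 29.1%, and it holds 29.4%. Later, hours and loading part: a flask at Saturday's loading stopped at 90.0 min has the same dose as Monday's, yet shows 50.6% against 40.7%. In Monday's, the substrates interconvert with a relaxation half-life of 3.50 h, in a step with no catalyst in it. Left until 30.0 h, Monday's falls to 16.8%.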